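The route rests on cutting the C2–C3 bond of the dihydrofuran ring. C2 carries O1 and a 3-acetoxyprop-1-en-2-yl group and sits next to the carbinol C3, the pattern left when a γ-aryloxyallyl metal adds to an ortho formyl group. The precursor is therefore an achiral aryl enol ether, ArO–CH=C(CH2OAc)2, with the aldehyde ortho to the ether oxygen, the acetyl group in place and the second phenol silylated. One palladium-catalysed reductive (umpolung) allylation ionises one acetate, forms C2–C3, closes the furan ring, sets both stereocentres cis and leaves the other acetate as the side-chain ester of the target. Angeloylation and desilylation finish the synthesis.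

Key step: step 5

Remark: the sense of induction of the phosphoramidite in step 5 cannot be predicted with confidence; the ligand enantiomer named is assumed to direct addition to the Si face of the formyl group, and its mirror image would be used if a screen showed the opposite sense.

Step 1
Reactants: 1 2,4-dihydroxyacetophenone
Product: 2 5-acetyl-2,4-dihydroxybenzaldehyde
Conditions: Cl2CHOMe (1.2 equiv), TiCl4 (3.5 equiv), CH2Cl2, 0 °C to rt; then ice/1 M HCl
Reagents that add atoms: dichloromethyl methyl ether, COC(Cl)Cl (formyl carbon); water, O (formyl oxygen, on hydrolytic work-up)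
Why: Rieche formylation, a Friedel–Crafts-type substitution in which TiCl4 binds the phenoxide and should deliver the electrophile to C5, the open position ortho to the 4-hydroxyl and para to the chelated 2-hydroxyl (the site at which this ring is also acetylated and brominated), while the new carbonyl group deactivates the ring against a second substitution.

Step 2
Reactants: 3 2-methylenepropane-1,3-diyl diacetate
Product: 5 2-(bromomethylidene)propane-1,3-diyl diacetate, via dibromide 4 (not isolated)
Conditions: Br2 (1.0 equiv), CH2Cl2, 0 °C; then DBU (1.2 equiv), 0 °C to rt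
Reagents that add atoms: bromine, BrBr
Why: Bromine adds across the 1,1-disubstituted alkene and DBU then effects E2 loss of HBr from the tertiary bromide and the acidic CH2Br hydrogen, the usual course for R2C(Br)–CH2Br dibromides, giving a 1-bromoalkene without E/Z isomers because both alkene substituents are CH2OAc, while the neopentyl-type primary bromide resists substitution by the amidine.

Step 3
Reactants: 2 5-acetyl-2,4-dihydroxybenzaldehyde; 5 2-(bromomethylidene)propane-1,3-diyl diacetate
Product: 6 2-[(4-acetyl-2-formyl-5-hydroxyphenoxy)methylidene]propane-1,3-diyl diacetate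
Conditions: CuI (10 mol %), N,N-dimethylglycine (20 mol %), Cs2CO3 (1.1 equiv), 5 (1.1 equiv), 1,4-dioxane, 80 °C
Reagents that add atoms: none
Why: Ullmann-type C–O coupling of a vinyl bromide with a phenoxide under monovalent copper/amino acid catalysis; with one equivalent of base the hydroxyl ortho to the formyl group, which is the more acidic, the less hindered and the more weakly chelated of the two, is expected to react, and the acetates should tolerate carbonate in an aprotic solvent.

Step 4
Reactants: 6 2-[(4-acetyl-2-formyl-5-hydroxyphenoxy)methylidene]propane-1,3-diyl diacetate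
Product: 7 2-[(4-acetyl-5-(tert-butyldimethylsilyloxy)-2-formylphenoxy)methylidene]propane-1,3-diyl diacetate
Conditions: TBSCl (1.3 equiv), imidazole (2.5 equiv), DMAP (cat.), DMF, rt; chromatography on Et3N-deactivated silica
Reagents that add atoms: tert-butyldimethylsilyl chloride, CC(C)(C)[Si](C)(C)Cl
Why: Imidazole/DMAP-mediated silylation of the only free (acetyl-chelated) phenol under non-acidic conditions that should leave the acid-sensitive enol ether, the aldehyde and the acetates untouched.

Step 5
Reactants: 7 2-[(4-acetyl-5-(tert-butyldimethylsilyloxy)-2-formylphenoxy)methylidene]propane-1,3-diyl diacetate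
Product: 9 2-[(2R,3R)-5-acetyl-6-(tert-butyldimethylsilyloxy)-3-hydroxy-2,3-dihydro-1-benzofuran-2-yl]prop-2-en-1-yl acetate (2,3-cis), via diethylborinate 8 (not isolated)
Conditions: Pd(OAc)2 (5 mol %), (S)-BINOL-derived N,N-bis[(S)-1-phenylethyl]phosphoramidite (12 mol %), Et3B (2.2 equiv), 4 Å MS, THF (0.03 M), 0 °C to rt; then pH 7 buffer
Reagents that add atoms: none
Why: Proposed new method: zerovalent palladium (formed in the flask from Pd(OAc)2, the ligand and Et3B) ionises one of the two equivalent acetates of 7, each a vinylogous acetal acetate activated by the enol ether oxygen, to a 1-aryloxy-2-(acetoxymethyl)allylpalladium cation (syn/anti equilibration makes the choice of acetate irrelevant); Et3B then makes this allyl unit nucleophilic by ethyl transfer to palladium with loss of ethene, and the oxygen-bearing γ carbon of the CH2-bound allyl metal adds to the ortho formyl carbon, boron ending on the new alkoxide as 8. The closest known reaction type is the palladium/Et3B (or Et2Zn, InI) umpolung allylation of aldehydes with allylic acetates, known intermolecularly, in ligand-controlled asymmetric form and intramolecularly with carbon tethers, together with the addition of γ-alkoxyallyl metals to aldehydes; an aryl enol ether bis-acetate cyclising onto an ortho aldehyde has not been shown. The furan ring closes by 5-exo-trig attack of C2 on the carbonyl carbon C3, and since attack through the CH2 terminus would need a seven-membered ring, the tether secures γ regioselectivity. C2 and C3 should come out cis because in the closed six-membered transition state, with the metal bridging the aldehyde oxygen and the allyl CH2, the carbonyl oxygen and the central allyl carbon have to lie on the same face of the nearly planar benzo-fused five-membered ring. The absolute configuration (addition to the Si face of the formyl carbon gives 3R and with it 2R) must be imposed by the phosphoramidite, which requires the C–C bond to form while the allyl group is still on ligated palladium; this is the least certain point. The aryl methyl ketone should be spared because the allyl unit is delivered intramolecularly to the neighbouring aldehyde, and the surviving acetate should persist because it is now a plain allylic acetate that ionises more slowly than the oxygen-activated acetates of 7, helped by low temperature, dilution and a small excess of Et3B.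

Step 6
Reactants: 9 2-[(2R,3R)-5-acetyl-6-(tert-butyldimethylsilyloxy)-3-hydroxy-2,3-dihydro-1-benzofuran-2-yl]prop-2-en-1-yl acetate; 10 angelic acid [(Z)-2-methylbut-2-enoic acid]
Product: 12 (2R,3R)-2-[3-(acetyloxy)prop-1-en-2-yl]-5-acetyl-6-(tert-butyldimethylsilyloxy)-2,3-dihydro-1-benzofuran-3-yl (Z)-2-methylbut-2-enoate, via mixed anhydride 11 (not isolated)
Conditions: 10 (2 equiv), 2,4,6-trichlorobenzoyl chloride (2 equiv), Et3N (2.2 equiv), toluene, rt; then 9, toluene, 75 °C
Reagents that add atoms: none
Why: Yamaguchi esterification through the preformed mixed anhydride, heated with the alcohol in the absence of a nucleophilic catalyst, is the established way to acylate hindered secondary alcohols with angelic acid without Z-to-E isomerisation to the tiglate, and since the C3–O bond is not broken both stereocentres are retained.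

Step 7
Reactants: 12 (2R,3R)-2-[3-(acetyloxy)prop-1-en-2-yl]-5-acetyl-6-(tert-butyldimethylsilyloxy)-2,3-dihydro-1-benzofuran-3-yl (Z)-2-methylbut-2-enoate
Product: 13 (2R,3R)-2-[3-(acetyloxy)prop-1-en-2-yl]-5-acetyl-6-hydroxy-2,3-dihydro-1-benzofuran-3-yl (Z)-2-methylbut-2-enoate (target)
Conditions: TBAF/AcOH (1:1, 1.5 equiv), THF, 0 °C
Reagents that add atoms: none
Why: Fluoride should cleave the aryl silyl ether, activated by the ortho acetyl group, rapidly at 0 °C, and the acetic acid buffer keeps the liberated phenol protonated so that neither ester migration nor expulsion of the para-benzylic angelate is expected.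

Compound list
1 | 2,4-dihydroxyacetophenone | CC(=O)c1ccc(O)cc1O | starting material
2 | 5-acetyl-2,4-dihydroxybenzaldehyde | O=Cc1cc(C(C)=O)c(O)cc1O | intermediate
3 | 2-methylenepropane-1,3-diyl diacetate | C=C(COC(C)=O)COC(C)=O | starting material
4 | 2-bromo-2-(bromomethyl)propane-1,3-diyl diacetate (not isolated) | CC(=O)OCC(Br)(CBr)COC(C)=O | intermediate
5 | 2-(bromomethylidene)propane-1,3-diyl diacetate | CC(=O)OCC(=CBr)COC(C)=O | intermediate
6 | 2-[(4-acetyl-2-formyl-5-hydroxyphenoxy)methylidene]propane-1,3-diyl diacetate | CC(=O)OCC(COC(C)=O)=COc1cc(O)c(C(C)=O)cc1C=O | intermediate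
7 | 2-[(4-acetyl-5-(tert-butyldimethylsilyloxy)-2-formylphenoxy)methylidene]propane-1,3-diyl diacetate (key-step precursor) | CC(=O)OCC(COC(C)=O)=COc1cc(O[Si](C)(C)C(C)(C)C)c(C(C)=O)cc1C=O | intermediate
8 | O-diethylboryl derivative (diethylborinate) of 9 (not isolated) | C=C(COC(C)=O)[C@H]1Oc2cc(O[Si](C)(C)C(C)(C)C)c(C(C)=O)cc2[C@H]1OB(CC)CC | intermediate
9 | 2-[(2R,3R)-5-acetyl-6-(tert-butyldimethylsilyloxy)-3-hydroxy-2,3-dihydro-1-benzofuran-2-yl]prop-2-en-1-yl acetate (2,3-cis; key-step product) | C=C(COC(C)=O)[C@H]1Oc2cc(O[Si](C)(C)C(C)(C)C)c(C(C)=O)cc2[C@H]1O | intermediate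
10 | angelic acid, (Z)-2-methylbut-2-enoic acid | C/C=C(/C)C(=O)O | starting material
11 | (Z)-2-methylbut-2-enoic 2,4,6-trichlorobenzoic anhydride (not isolated) | C/C=C(/C)C(=O)OC(=O)c1c(Cl)cc(Cl)cc1Cl | intermediate
12 | (2R,3R)-2-[3-(acetyloxy)prop-1-en-2-yl]-5-acetyl-6-(tert-butyldimethylsilyloxy)-2,3-dihydro-1-benzofuran-3-yl (Z)-2-methylbut-2-enoate | C=C(COC(C)=O)[C@H]1Oc2cc(O[Si](C)(C)C(C)(C)C)c(C(C)=O)cc2[C@H]1OC(=O)/C(C)=C\C | intermediate
13 | (2R,3R)-2-[3-(acetyloxy)prop-1-en-2-yl]-5-acetyl-6-hydroxy-2,3-dihydro-1-benzofuran-3-yl (Z)-2-methylbut-2-enoate | C=C(COC(C)=O)[C@H]1Oc2cc(O)c(C(C)=O)cc2[C@H]1OC(=O)/C(C)=C\C | target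

Total step count: 7
Longest linear sequence: 6 steps (steps 1, 3, 4, 5, 6, 7 from compound 1; equally steps 2 to 7 from compound 3)

Steps most likely to fail

1. Step 5 (the new method). Three processes could defeat it:
- The allyl group may pass from palladium to boron before the C–C bond forms, so that the chiral ligand no longer takes part in choosing the aldehyde face.
- Trace water may cleave the enol ether through the oxygen-stabilised allyl cation.
- The remaining allylic acetate may ionise again, leading to reduction or to etherification by the neighbouring cis alkoxide.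

The fallback uses known reaction types only and closes O1–C2 instead of C2–C3. It sets out from 2 and 5 and returns to the route at 9. Compound 2 would be bis-silylated (TBSCl, imidazole, DMF) to 5-acetyl-2,4-bis(tert-butyldimethylsilyloxy)benzaldehyde F1. An asymmetric Nozaki–Hiyama–Kishi coupling of F1 with vinyl bromide 5 (CrCl2, NiCl2 cat., chiral oxazoline–sulfonamide ligand, Et3N, THF) is selective for the aldehyde over the methyl ketone and inert to the acetates. It should give the allylic alcohol 2-[(2S)-2-[5-acetyl-2,4-bis(tert-butyldimethylsilyloxy)phenyl]-2-hydroxyethylidene]propane-1,3-diyl diacetate F2, whose S carbinol corresponds to 3R after ring closure because the CIP priorities change. Both silyl ethers would be removed (TBAF/AcOH, THF, 0 °C) to give 2-[(2S)-2-(5-acetyl-2,4-dihydroxyphenyl)-2-hydroxyethylidene]propane-1,3-diyl diacetate F3. An intramolecular Tsuji–Trost O-allylation (Pd2(dba)3·CHCl3, the matched enantiomer of N,N'-(cyclohexane-1,2-diyl)bis[2-(diphenylphosphino)benzamide], Et3N, CH2Cl2, rt, stopped at full conversion) would then ionise one acetate. The phenol ortho to the side chain attacks the substituted allyl terminus in a 5-exo sense, the ligand choosing the allyl face that places the new side chain cis to the hydroxyl. This should give 2-[(2R,3R)-5-acetyl-3,6-dihydroxy-2,3-dihydro-1-benzofuran-2-yl]prop-2-en-1-yl acetate F4. Phenol-selective silylation (TBSCl 1.05 equiv, imidazole, DMF, 0 °C) returns to 9.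

2. Step 3. Two processes are of concern:
- Discrimination between the two chelated phenols may be incomplete, with vinylation at the hydroxyl next to the acetyl group or at both.
- Base may induce Claisen–Schmidt condensation between the methyl ketone and the aldehyde.

The fallback differentiates the two oxygens before the aldehyde exists, using the reliable preference of 1 for reaction at its 4-hydroxyl. It sets out from 1 and returns at 7, by-passing 2 and 6. Benzylation (BnBr, K2CO3, acetone) should give 1-[4-(benzyloxy)-2-hydroxyphenyl]ethanone F5. Silylation (TBSCl, imidazole, DMAP, DMF) gives 1-[4-(benzyloxy)-2-(tert-butyldimethylsilyloxy)phenyl]ethanone F6. Hydrogenolysis (H2, Pd/C, EtOAc) gives 1-[2-(tert-butyldimethylsilyloxy)-4-hydroxyphenyl]ethanone F7. Magnesium-mediated ortho-formylation (MgCl2, Et3N, paraformaldehyde, MeCN, reflux) at the unhindered position next to the only free hydroxyl gives 5-acetyl-2-hydroxy-4-(tert-butyldimethylsilyloxy)benzaldehyde F8. Its single free phenol is then vinylated with 5 (CuI, N,N-dimethylglycine, K3PO4 in place of Cs2CO3 to spare the silyl ether, dioxane) to give 7.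

3. Step 6. Three processes are of concern:
- The angelate may isomerise to the E (tiglate) ester during acyl transfer.
- Acylation of the hindered cis alcohol may be sluggish.
- The silyl group may be lost, followed by acylation of the phenol.

The fallback builds the Z alkene on the ester instead of transferring it. It sets out from 9 and returns at 12. Steglich esterification (DCC, DMAP cat., CH2Cl2, 0 °C) of 9 with 2-[bis(2,2,2-trifluoroethoxy)phosphoryl]propanoic acid should give (2R,3R)-2-[3-(acetyloxy)prop-1-en-2-yl]-5-acetyl-6-(tert-butyldimethylsilyloxy)-2,3-dihydro-1-benzofuran-3-yl 2-[bis(2,2,2-trifluoroethoxy)phosphoryl]propanoate F9, a mixture of epimers at the phosphorus-bearing carbon. Still–Gennari olefination (KN(SiMe3)2, 18-crown-6, THF, −78 °C; acetaldehyde) should then give the (Z)-2-methylbut-2-enoate 12.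

Further compounds
F1 | step 5 | 5-acetyl-2,4-bis(tert-butyldimethylsilyloxy)benzaldehyde | CC(=O)c1cc(C=O)c(O[Si](C)(C)C(C)(C)C)cc1O[Si](C)(C)C(C)(C)C
F2 | step 5 | 2-[(2S)-2-[5-acetyl-2,4-bis(tert-butyldimethylsilyloxy)phenyl]-2-hydroxyethylidene]propane-1,3-diyl diacetate | O[C@@H](C=C(COC(C)=O)COC(C)=O)c1cc(C(C)=O)c(O[Si](C)(C)C(C)(C)C)cc1O[Si](C)(C)C(C)(C)C
F3 | step 5 | 2-[(2S)-2-(5-acetyl-2,4-dihydroxyphenyl)-2-hydroxyethylidene]propane-1,3-diyl diacetate | O[C@@H](C=C(COC(C)=O)COC(C)=O)c1cc(C(C)=O)c(O)cc1O
F4 | step 5 | 2-[(2R,3R)-5-acetyl-3,6-dihydroxy-2,3-dihydro-1-benzofuran-2-yl]prop-2-en-1-yl acetate | C=C(COC(C)=O)[C@H]1Oc2cc(O)c(C(C)=O)cc2[C@H]1O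
F5 | step 3 | 1-[4-(benzyloxy)-2-hydroxyphenyl]ethanone | CC(=O)c1ccc(OCc2ccccc2)cc1O
F6 | step 3 | 1-[4-(benzyloxy)-2-(tert-butyldimethylsilyloxy)phenyl]ethanone | CC(=O)c1ccc(OCc2ccccc2)cc1O[Si](C)(C)C(C)(C)C
F7 | step 3 | 1-[2-(tert-butyldimethylsilyloxy)-4-hydroxyphenyl]ethanone | CC(=O)c1ccc(O)cc1O[Si](C)(C)C(C)(C)C
F8 | step 3 | 5-acetyl-2-hydroxy-4-(tert-butyldimethylsilyloxy)benzaldehyde | CC(=O)c1cc(C=O)c(O)cc1O[Si](C)(C)C(C)(C)C
F9 | step 6 | (2R,3R)-2-[3-(acetyloxy)prop-1-en-2-yl]-5-acetyl-6-(tert-butyldimethylsilyloxy)-2,3-dihydro-1-benzofuran-3-yl 2-[bis(2,2,2-trifluoroethoxy)phosphoryl]propanoate | C=C(COC(C)=O)[C@H]1Oc2cc(O[Si](C)(C)C(C)(C)C)c(C(C)=O)cc2[C@H]1OC(=O)C(C)P(=O)(OCC(F)(F)F)OCC(F)(F)F
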